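## Retrosynthetic overview

1. 19 ⇒ 18: the C2–OH bond and the 2R hemiketal centre are made last, by a catalyst-controlled enantioselective α-hydroxylation (the proposed new step).
2. 18 ⇒ 14: the furanone ring is the only ring formed (the benzene ring is bought); it is closed at the aryl–C3 bond by Parham cyclisation of an aryl bromide onto a morpholine amide.
3. 14 ⇒ 12 + 9: the C2–C1' bond comes from alkylation of an aryloxyacetamide enolate with the allylic bromide.
4. 9 ⇒ 3: the C8'–C9' bond and the 8'R carbinol come from Brown allylboration of an enal; the prenyl terminus comes from cross-metathesis.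
5. 3 ⇒ 1 by allylic oxidation of geranyl acetate; 12 ⇒ 10 + 11 by Williamson etherification.

Assumption: the C2 hemiketal of 19 keeps its configuration when kept neutral, aprotic and cold (ring opening to the 1,2-diketone needs acid or base), so it is made in the last step and not processed further; C2 of 14, 17 and 18 is an inconsequential epimer mixture.

## Route

Step 1
Reactants: 1 geranyl acetate [(2E)-3,7-dimethylocta-2,6-dien-1-yl acetate]
Product: 2 (2E,6E)-8-hydroxy-3,7-dimethylocta-2,6-dien-1-yl acetate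
Conditions: SeO2 (0.3 equiv), tBuOOH (70% aq., 3 equiv), salicylic acid (0.1 equiv), CH2Cl2, rt, 24 h
Reagents that add atoms: tert-butyl hydroperoxide, CC(C)(C)OO (terminal oxygen source); selenium dioxide, O=[Se]=O (catalytic oxygen carrier)
Why: Catalytic SeO2/tBuOOH allylic oxidation (ene reaction then [2,3]-sigmatropic shift) hydroxylates the (E)-methyl of the electron-rich terminal trisubstituted alkene and leaves the acetate-deactivated 2,3-alkene alone.

Step 2
Reactants: 2 (2E,6E)-8-hydroxy-3,7-dimethylocta-2,6-dien-1-yl acetate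
Product: 3 (2E,6E)-3,7-dimethyl-8-oxoocta-2,6-dien-1-yl acetate
Conditions: TEMPO (10 mol %), PhI(OAc)2 (1.1 equiv), CH2Cl2, rt
Reagents that add atoms: none
Why: TEMPO/PhI(OAc)2 (oxoammonium) oxidation takes the primary allylic alcohol to the enal without over-oxidation or E/Z isomerisation.

Step 3
Reactants: 3 (2E,6E)-3,7-dimethyl-8-oxoocta-2,6-dien-1-yl acetate
Product: 5 (2E,6E,8R)-8-hydroxy-3,7-dimethylundeca-2,6,10-trien-1-yl acetate, via borinate ester 4 (not isolated)
Conditions: (+)-Ipc2B(allyl) (1 M in pentane, 1.3 equiv), Et2O, −78 °C, 2 h; then NaBO3·4H2O, THF/H2O, rt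
Reagents that add atoms: (+)-B-allyldiisopinocampheylborane [lIpc2B(allyl), the enantiomer built from (−)-α-pinene], C=CCB([C@H]1C[C@H]2C[C@@H]([C@@H]1C)C2(C)C)[C@H]1C[C@H]2C[C@@H]([C@@H]1C)C2(C)C
Why: Brown allylboration through a chair Zimmerman–Traxler transition state sets the 8R carbinol under reagent control (the (+)-α-pinene-derived antipode gives the S carbinol with α-substituted enals, so this reagent gives R), and the mild perborate work-up frees the alcohol without touching the acetate.

Step 4
Reactants: 5 (2E,6E,8R)-8-hydroxy-3,7-dimethylundeca-2,6,10-trien-1-yl acetate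
Product: 6 (2E,6E,8R)-8-[(tert-butyldimethylsilyl)oxy]-3,7-dimethylundeca-2,6,10-trien-1-yl acetate
Conditions: TBSCl (1.5 equiv), imidazole (3 equiv), DMF, rt
Reagents that add atoms: tert-butyldimethylsilyl chloride, CC(C)(C)[Si](C)(C)Cl
Why: Standard imidazole-promoted silylation of a secondary alcohol; the stereocentre is not touched.

Step 5
Reactants: 6 (2E,6E,8R)-8-[(tert-butyldimethylsilyl)oxy]-3,7-dimethylundeca-2,6,10-trien-1-yl acetate
Product: 7 (2E,6E,8R)-8-[(tert-butyldimethylsilyl)oxy]-3,7,11-trimethyldodeca-2,6,10-trien-1-yl acetate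
Conditions: second-generation Grubbs catalyst RuCl2(=CHPh)(PCy3)(SIMes) (5 mol %), 2-methyl-2-butene/CH2Cl2 (1:1), 40 °C, sealed tube
Reagents that add atoms: 2-methyl-2-butene, CC=C(C)C
Why: Olefin cross-metathesis in which only the monosubstituted alkene engages the ruthenium carbene and excess 2-methyl-2-butene caps it as the prenyl terminus, the existing trisubstituted alkenes being inert.

Step 6
Reactants: 7 (2E,6E,8R)-8-[(tert-butyldimethylsilyl)oxy]-3,7,11-trimethyldodeca-2,6,10-trien-1-yl acetate
Product: 8 (2E,6E,8R)-8-[(tert-butyldimethylsilyl)oxy]-3,7,11-trimethyldodeca-2,6,10-trien-1-ol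
Conditions: K2CO3 (0.2 equiv), MeOH, 0 °C to rt
Reagents that add atoms: none
Why: Base-catalysed transesterification (methanolysis) removes the acetate while the silyl ether survives.

Step 7
Reactants: 8 (2E,6E,8R)-8-[(tert-butyldimethylsilyl)oxy]-3,7,11-trimethyldodeca-2,6,10-trien-1-ol
Product: 9 (2E,6E,8R)-1-bromo-8-[(tert-butyldimethylsilyl)oxy]-3,7,11-trimethyldodeca-2,6,10-triene
Conditions: CBr4 (1.3 equiv), PPh3 (1.4 equiv), CH2Cl2, −20 to 0 °C; used crude after a short silica plug
Reagents that add atoms: carbon tetrabromide, BrC(Br)(Br)Br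
Why: Appel reaction: SN2 displacement of the alkoxyphosphonium by bromide gives the primary allylic bromide at low temperature without allylic transposition or loss of E geometry.

Step 8
Reactants: 10 2-bromo-3-methylphenol; 11 4-(chloroacetyl)morpholine [2-chloro-1-(morpholin-4-yl)ethan-1-one]
Product: 12 2-(2-bromo-3-methylphenoxy)-1-(morpholin-4-yl)ethan-1-one
Conditions: K2CO3 (1.5 equiv), KI (10 mol %), MeCN, 70 °C
Reagents that add atoms: none
Why: Williamson ether synthesis: the phenoxide displaces the activated α-chloroamide chloride under iodide catalysis.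

Step 9
Reactants: 12 2-(2-bromo-3-methylphenoxy)-1-(morpholin-4-yl)ethan-1-one; 9 (2E,6E,8R)-1-bromo-8-[(tert-butyldimethylsilyl)oxy]-3,7,11-trimethyldodeca-2,6,10-triene
Product: 14 (4E,8E,10R)-2-(2-bromo-3-methylphenoxy)-10-[(tert-butyldimethylsilyl)oxy]-5,9,13-trimethyl-1-(morpholin-4-yl)tetradeca-4,8,12-trien-1-one (both C2 epimers), via lithium enolate 13 (not isolated)
Conditions: LiN(iPr)2 (1.1 equiv), THF, −78 °C, 30 min; then 9, −78 to −30 °C
Reagents that add atoms: lithium diisopropylamide, [Li]N(C(C)C)C(C)C (supplies the lithium of 13 only)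
Why: Amide enolate alkylation: the lithium enolate reacts SN2 at the primary allylic bromide with retention of both E alkenes, and the new α-centre is formed as a mixture that does not matter because it becomes the enolisable C2 of the benzofuranone.

Step 10
Reactants: 14 (4E,8E,10R)-2-(2-bromo-3-methylphenoxy)-10-[(tert-butyldimethylsilyl)oxy]-5,9,13-trimethyl-1-(morpholin-4-yl)tetradeca-4,8,12-trien-1-one
Product: 17 2-[(2E,6E,8R)-8-[(tert-butyldimethylsilyl)oxy]-3,7,11-trimethyldodeca-2,6,10-trien-1-yl]-4-methyl-1-benzofuran-3(2H)-one (both C2 epimers), via aryllithium 15 (not isolated), via lithium hemiaminal alkoxide 16 (not isolated)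
Conditions: tBuLi (2.1 equiv), THF, −78 °C, 20 min; then degassed H2O, −78 °C to rt, under Ar
Reagents that add atoms: tert-butyllithium, [Li]C(C)(C)C (supplies the lithium of 15 and 16 only)
Why: Parham cyclisation (bromine–lithium exchange, then 5-exo intramolecular acylation): the aryllithium adds to the morpholine amide to give a stable tetrahedral alkoxide that releases the ketone only on quench, closing the furanone ring without over-addition.

Step 11
Reactants: 17 2-[(2E,6E,8R)-8-[(tert-butyldimethylsilyl)oxy]-3,7,11-trimethyldodeca-2,6,10-trien-1-yl]-4-methyl-1-benzofuran-3(2H)-one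
Product: 18 2-[(2E,6E,8R)-8-hydroxy-3,7,11-trimethyldodeca-2,6,10-trien-1-yl]-4-methyl-1-benzofuran-3(2H)-one (both C2 epimers)
Conditions: HF·pyridine, pyridine, THF, 0 °C to rt, under Ar
Reagents that add atoms: none
Why: Fluoride-mediated desilylation with pyridine-buffered HF removes the silyl ether without base (no enolate, so no autoxidation at C2) and without ionising the allylic alcohol; 8R is untouched.

Step 12
Reactants: 18 2-[(2E,6E,8R)-8-hydroxy-3,7,11-trimethyldodeca-2,6,10-trien-1-yl]-4-methyl-1-benzofuran-3(2H)-one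
Product: 19 (2R)-2-hydroxy-2-[(2E,6E,8R)-8-hydroxy-3,7,11-trimethyldodeca-2,6,10-trien-1-yl]-4-methyl-1-benzofuran-3(2H)-one
Conditions: trans-2,6-di-tert-butyl-2,3,5,6-tetrahydro-1H-imidazo[1,2-a]imidazole (chiral bicyclic guanidine, 10 mol %, used as whichever enantiomer delivers 2R), rac-trans-3-phenyl-2-(phenylsulfonyl)oxaziridine (1.3 equiv), toluene, 4 Å MS, −50 °C, Ar, dark; cold filtration through neutral silica
Reagents that add atoms: 3-phenyl-2-(phenylsulfonyl)oxaziridine, O=S(=O)(N1OC1c1ccccc1)c1ccccc1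
Why: Proposed new method: catalytic enantioselective α-hydroxylation of a 2-alkylbenzofuran-3(2H)-one to a tertiary hemiketal; the C2–H is acidic because its conjugate base is an aromatic benzofuran-3-olate, so the guanidine deprotonates it reversibly to a guanidinium enolate held by one N–H···O hydrogen bond while the second N–H binds a sulfonyl oxygen of the oxaziridine, and attack of enolate C2 on the oxaziridine oxygen inside this C2-symmetric pocket forms the C2–O bond on one face and sets 2R under catalyst control (both C2 epimers of 18 converge through the planar enolate, the remote 8'R centre exerts no bias, the facial sense cannot be predicted in advance, and the catalyst enantiomer is chosen after a first run so that 2R is formed); the hemiketal O–H is much less acidic than the substrate C–H, so the product leaves neutral and the ring-opening hemiketal alkoxide is not populated, and the oxaziridine does not touch trisubstituted alkenes, the secondary alcohol or the guanidine at −50 °C; the closest known reaction types are guanidine-catalysed α-hydroxylation of β-dicarbonyl compounds with N-sulfonyloxaziridines and the Davis oxidation of preformed ketone enolates.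

## Compound list

1 | geranyl acetate, (2E)-3,7-dimethylocta-2,6-dien-1-yl acetate | CC(C)=CCC/C(C)=C/COC(C)=O | starting material
2 | (2E,6E)-8-hydroxy-3,7-dimethylocta-2,6-dien-1-yl acetate | OC/C(C)=C/CC/C(C)=C/COC(C)=O | intermediate
3 | (2E,6E)-3,7-dimethyl-8-oxoocta-2,6-dien-1-yl acetate | O=C/C(C)=C/CC/C(C)=C/COC(C)=O | intermediate
4 | (2E,6E,8R)-8-[(diisopinocampheylboranyl)oxy]-3,7-dimethylundeca-2,6,10-trien-1-yl acetate (Ipc groups from (−)-α-pinene) | C=CC[C@@H](OB([C@H]1C[C@H]2C[C@@H]([C@@H]1C)C2(C)C)[C@H]1C[C@H]2C[C@@H]([C@@H]1C)C2(C)C)/C(C)=C/CC/C(C)=C/COC(C)=O | intermediate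
5 | (2E,6E,8R)-8-hydroxy-3,7-dimethylundeca-2,6,10-trien-1-yl acetate | C=CC[C@@H](O)/C(C)=C/CC/C(C)=C/COC(C)=O | intermediate
6 | (2E,6E,8R)-8-[(tert-butyldimethylsilyl)oxy]-3,7-dimethylundeca-2,6,10-trien-1-yl acetate | C=CC[C@@H](O[Si](C)(C)C(C)(C)C)/C(C)=C/CC/C(C)=C/COC(C)=O | intermediate
7 | (2E,6E,8R)-8-[(tert-butyldimethylsilyl)oxy]-3,7,11-trimethyldodeca-2,6,10-trien-1-yl acetate | CC(C)=CC[C@@H](O[Si](C)(C)C(C)(C)C)/C(C)=C/CC/C(C)=C/COC(C)=O | intermediate
8 | (2E,6E,8R)-8-[(tert-butyldimethylsilyl)oxy]-3,7,11-trimethyldodeca-2,6,10-trien-1-ol | CC(C)=CC[C@@H](O[Si](C)(C)C(C)(C)C)/C(C)=C/CC/C(C)=C/CO | intermediate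
9 | (2E,6E,8R)-1-bromo-8-[(tert-butyldimethylsilyl)oxy]-3,7,11-trimethyldodeca-2,6,10-triene | CC(C)=CC[C@@H](O[Si](C)(C)C(C)(C)C)/C(C)=C/CC/C(C)=C/CBr | intermediate
10 | 2-bromo-3-methylphenol | Cc1cccc(O)c1Br | starting material
11 | 4-(chloroacetyl)morpholine, 2-chloro-1-(morpholin-4-yl)ethan-1-one | O=C(CCl)N1CCOCC1 | starting material
12 | 2-(2-bromo-3-methylphenoxy)-1-(morpholin-4-yl)ethan-1-one | Cc1cccc(OCC(=O)N2CCOCC2)c1Br | intermediate
13 | lithium 2-(2-bromo-3-methylphenoxy)-1-(morpholin-4-yl)ethen-1-olate (lithium enolate of 12) | [Li]OC(=COc1cccc(C)c1Br)N1CCOCC1 | intermediate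
14 | (4E,8E,10R)-2-(2-bromo-3-methylphenoxy)-10-[(tert-butyldimethylsilyl)oxy]-5,9,13-trimethyl-1-(morpholin-4-yl)tetradeca-4,8,12-trien-1-one (both C2 epimers) | CC(C)=CC[C@@H](O[Si](C)(C)C(C)(C)C)/C(C)=C/CC/C(C)=C/CC(Oc1cccc(C)c1Br)C(=O)N1CCOCC1 | intermediate
15 | aryllithium from 14 (lithium in place of bromine) | CC(C)=CC[C@@H](O[Si](C)(C)C(C)(C)C)/C(C)=C/CC/C(C)=C/CC(Oc1cccc(C)c1[Li])C(=O)N1CCOCC1 | intermediate
16 | lithium 2-[(2E,6E,8R)-8-[(tert-butyldimethylsilyl)oxy]-3,7,11-trimethyldodeca-2,6,10-trien-1-yl]-4-methyl-3-(morpholin-4-yl)-2,3-dihydro-1-benzofuran-3-olate | CC(C)=CC[C@@H](O[Si](C)(C)C(C)(C)C)/C(C)=C/CC/C(C)=C/CC1Oc2cccc(C)c2C1(O[Li])N1CCOCC1 | intermediate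
17 | 2-[(2E,6E,8R)-8-[(tert-butyldimethylsilyl)oxy]-3,7,11-trimethyldodeca-2,6,10-trien-1-yl]-4-methyl-1-benzofuran-3(2H)-one (both C2 epimers) | CC(C)=CC[C@@H](O[Si](C)(C)C(C)(C)C)/C(C)=C/CC/C(C)=C/CC1Oc2cccc(C)c2C1=O | intermediate
18 | 2-[(2E,6E,8R)-8-hydroxy-3,7,11-trimethyldodeca-2,6,10-trien-1-yl]-4-methyl-1-benzofuran-3(2H)-one (both C2 epimers) | CC(C)=CC[C@@H](O)/C(C)=C/CC/C(C)=C/CC1Oc2cccc(C)c2C1=O | intermediate
19 | (2R)-2-hydroxy-2-[(2E,6E,8R)-8-hydroxy-3,7,11-trimethyldodeca-2,6,10-trien-1-yl]-4-methyl-1-benzofuran-3(2H)-one | CC(C)=CC[C@@H](O)/C(C)=C/CC/C(C)=C/C[C@@]1(O)Oc2cccc(C)c2C1=O | target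

## Step count and risks

Total step count: 12. Longest linear sequence: 11 steps (1 to 19 through steps 1–7 and 9–12; step 8 lies on the short branch).

Three steps most likely to fail:

Step 12 (proposed new hydroxylation). The risks are low facial selectivity, slow turnover, or epimerisation of the hemiketal. The fallback uses known reagent-controlled Davis enolate oxidation; it sets out from 17 and comes back at 19. Compound 17 is converted into its sodium enolate (NaN(SiMe3)2, THF, −78 °C) and oxidised with enantiopure (8,8-dichlorocamphorylsulfonyl)oxaziridine (the antipode that gives 2R), then quenched at −78 °C with AcOH. This gives (2R)-2-[(2E,6E,8R)-8-[(tert-butyldimethylsilyl)oxy]-3,7,11-trimethyldodeca-2,6,10-trien-1-yl]-2-hydroxy-4-methyl-1-benzofuran-3(2H)-one F1. Desilylation with HF·pyridine/pyridine in THF at 0 °C then delivers 19. Any minor C2 epimer is a diastereomer and can be removed by HPLC.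

Step 10 (Parham cyclisation). The risks are proton transfer to the aryllithium or addition of tBuLi to the amide. The fallback builds the furanone ring first and attaches the chain afterwards; it sets out from 7 and comes back at 17. Commercial methyl 2-hydroxy-6-methylbenzoate is O-alkylated with methyl bromoacetate (K2CO3, DMF) to methyl 2-(2-methoxy-2-oxoethoxy)-6-methylbenzoate F2. Dieckmann cyclisation (NaOMe, MeOH/toluene) gives methyl 3-hydroxy-4-methyl-1-benzofuran-2-carboxylate F3. After deprotonation (NaH, THF), F3 is C-allylated with acetate 7 under Pd(PPh3)4 catalysis (zerovalent palladium, Tsuji–Trost reaction; O-allylation is reversible, so the linear C-allyl product collects). This gives methyl 2-[(2E,6E,8R)-8-[(tert-butyldimethylsilyl)oxy]-3,7,11-trimethyldodeca-2,6,10-trien-1-yl]-4-methyl-3-oxo-2,3-dihydro-1-benzofuran-2-carboxylate F4. Krapcho demethoxycarbonylation (LiCl, wet DMSO, 130 °C) then gives 17.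

Step 3 (Brown allylboration). The risks are insufficient enantioselectivity on the α-methyl enal or loss of the acetate on work-up. The fallback sets the carbinol by ketone reduction instead; it sets out from 3 and comes back at 5. Aldehyde 3 is allylated without stereocontrol (allyl bromide, Zn, THF/aq. NH4Cl, Barbier conditions) to racemic (2E,6E)-8-hydroxy-3,7-dimethylundeca-2,6,10-trien-1-yl acetate F5. Oxidation (Dess–Martin periodinane, NaHCO3, CH2Cl2, 0 °C) gives (2E,6E)-3,7-dimethyl-8-oxoundeca-2,6,10-trien-1-yl acetate F6. Corey–Bakshi–Shibata reduction with (S)-Me-CBS oxazaborolidine (20 mol %) and catecholborane (toluene, −78 °C) then returns 8R alcohol 5, the trisubstituted alkenyl group acting as the large substituent.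

## Further compounds

F1 | step 12 | (2R)-2-[(2E,6E,8R)-8-[(tert-butyldimethylsilyl)oxy]-3,7,11-trimethyldodeca-2,6,10-trien-1-yl]-2-hydroxy-4-methyl-1-benzofuran-3(2H)-one | CC(C)=CC[C@@H](O[Si](C)(C)C(C)(C)C)/C(C)=C/CC/C(C)=C/C[C@@]1(O)Oc2cccc(C)c2C1=O
F2 | step 10 | methyl 2-(2-methoxy-2-oxoethoxy)-6-methylbenzoate | COC(=O)COc1cccc(C)c1C(=O)OC
F3 | step 10 | methyl 3-hydroxy-4-methyl-1-benzofuran-2-carboxylate | COC(=O)c1oc2cccc(C)c2c1O
F4 | step 10 | methyl 2-[(2E,6E,8R)-8-[(tert-butyldimethylsilyl)oxy]-3,7,11-trimethyldodeca-2,6,10-trien-1-yl]-4-methyl-3-oxo-2,3-dihydro-1-benzofuran-2-carboxylate (both C2 epimers) | CC(C)=CC[C@@H](O[Si](C)(C)C(C)(C)C)/C(C)=C/CC/C(C)=C/CC1(C(=O)OC)Oc2cccc(C)c2C1=O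
F5 | step 3 | racemic (2E,6E)-8-hydroxy-3,7-dimethylundeca-2,6,10-trien-1-yl acetate | C=CCC(O)/C(C)=C/CC/C(C)=C/COC(C)=O
F6 | step 3 | (2E,6E)-3,7-dimethyl-8-oxoundeca-2,6,10-trien-1-yl acetate | C=CCC(=O)/C(C)=C/CC/C(C)=C/COC(C)=O
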